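**Retrosynthetic overview**
- The depside ester C–O bond between the ring A carboxyl and O4 of ring B is cut last; ring A acid 17 and ring B phenol 15 both come from one keto ester 14.
- 14 comes from homophthalate 10: the unhindered CH2CO2Me arm becomes the heptyl ketone, the hindered aryl ester is kept.
- 10 comes from 3,5-bis(benzyloxy)benzyne (released from silyl triflate 6) and dimethyl malonate by insertion into a malonate C–C sigma bond. The feature used: in ring A the carboxyl carbon on C1 sits between the oxygen-bearing C2 and C6, which carries the CH2 of the 2-oxononyl chain; ring B repeats this pattern (ester on C1, OH on C2, CH2 on C6), so one insertion product serves both rings.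
- No ring is formed in the route; both benzene rings come from 3,5-bis(benzyloxy)phenol 1, which is converted to 6 by ortho-bromination, O-silylation and retro-Brook rearrangement/triflation.

Key step: step 4

Remark: the target has no stereocentre; 3,5-bis(benzyloxy)phenol (1), dimethyl malonate (7) and heptylmagnesium bromide solution (12) are taken as purchasable.

**Step 1**
Reactants: 1 3,5-bis(benzyloxy)phenol
Product: 2 3,5-bis(benzyloxy)-2-bromophenol
Conditions: NBS (1.0 equiv), CH2Cl2, −78 °C → 0 °C
Reagents that add atoms: N-bromosuccinimide, O=C1CCC(=O)N1Br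
Why: Electrophilic aromatic bromination; in a non-polar solvent at low temperature the hydrogen-bonded phenol should direct NBS to the two equivalent ortho positions, which are also para to a benzyloxy group and less shielded than C4 between the two benzyloxy groups, and one equivalent of NBS limits dibromination.

**Step 2**
Reactants: 2 3,5-bis(benzyloxy)-2-bromophenol
Product: 3 [3,5-bis(benzyloxy)-2-bromophenoxy]trimethylsilane
Conditions: HMDS, THF, 70 °C; then evaporation
Reagents that add atoms: hexamethyldisilazane, C[Si](C)(C)N[Si](C)(C)C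
Why: O-silylation of a phenol with HMDS, driven by loss of ammonia, should give the silyl ether clean enough to be used crude.

**Step 3**
Reactants: 3 [3,5-bis(benzyloxy)-2-bromophenoxy]trimethylsilane
Product: 6 3,5-bis(benzyloxy)-2-(trimethylsilyl)phenyl trifluoromethanesulfonate, via aryllithium 4 (not isolated), via lithium 2-silylphenoxide 5 (not isolated)
Conditions: n-BuLi, THF, −100 → −78 °C; then Tf2O, −100 → −78 °C
Reagents that add atoms: trifluoromethanesulfonic anhydride, O=S(=O)(OS(=O)(=O)C(F)(F)F)C(F)(F)F
Why: Bromine–lithium exchange is faster than benzylic deprotonation at −100 °C, the aryllithium undergoes 1,3 O→C silyl migration (retro-Brook rearrangement) to the phenoxide, and this is O-sulfonylated by Tf2O.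

**Step 4**
Reactants: 6 3,5-bis(benzyloxy)-2-(trimethylsilyl)phenyl trifluoromethanesulfonate; 7 dimethyl malonate
Product: 10 dimethyl 3,5-bis(benzyloxy)homophthalate, via 3,5-bis(benzyloxy)benzyne 8 (not isolated), via cesium benzocyclobutenoxide 9 (not isolated)
Conditions: CsF (3 equiv), 7 (2 equiv), MeCN, 80 °C
Reagents that add atoms: none
Why: Fluoride attacks silicon of 6 and triflate leaves, giving aryne 8; the cesium enolate of 7 adds to the aryne carbon that carried the triflate (C1, remote from the C3 benzyloxy group), the resulting C2 aryl anion attacks an ester carbonyl of the malonate unit, and alkoxide 9 fragments by cleaving the former malonate C–C bond to the ester-stabilised benzylic enolate, which is protonated to 10. The closest known reaction type is the fluoride-induced insertion of arynes into the C–C sigma bond of malonates and beta-keto esters (aryne acyl-alkylation). The only ring closed is the transient four-membered ring of 9, formed by 4-exo-trig attack of the aryl anion on the ester and opened again in the same flask, so no ring remains in 10. No stereocentre is created. The step needs regioselective addition to the unsymmetrical aryne, and this is secured by the C3 benzyloxy group, whose inductive effect and distortion of the triple bond direct the nucleophile to C1 and leave the charge on C2 next to oxygen, so that the carboxyl ends up between the benzyloxy-bearing carbon and the CH2 arm. An excess of 7 keeps the acidic product from being arylated a second time.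

**Step 5**
Reactants: 10 dimethyl 3,5-bis(benzyloxy)homophthalate
Product: 11 2-[3,5-bis(benzyloxy)-2-(methoxycarbonyl)phenyl]acetic acid
Conditions: LiOH·H2O (1.2 equiv), THF/MeOH/H2O, 0 °C → rt; then 1 M HCl
Reagents that add atoms: lithium hydroxide, [Li+].[OH-]
Why: Chemoselective saponification; the aliphatic ester is unhindered, whereas the aryl ester is flanked by two ortho substituents and deactivated by two alkoxy donors, so only the CH2CO2Me group should hydrolyse.

**Step 6**
Reactants: 11 2-[3,5-bis(benzyloxy)-2-(methoxycarbonyl)phenyl]acetic acid; 12 heptylmagnesium bromide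
Product: 14 methyl 2,4-bis(benzyloxy)-6-(2-oxononyl)benzoate, via acid chloride 13 (not isolated)
Conditions: (COCl)2, cat. DMF, CH2Cl2, 0 °C → rt, evaporation; then 12 (1.1 equiv), Fe(acac)3 (3 mol%), THF, −78 °C
Reagents that add atoms: none
Why: Acid chloride formation under Vilsmeier catalysis followed by iron-catalysed acylation of the alkyl Grignard reagent, a cross-coupling that at −78 °C should outrun attack on the hindered aryl ester, addition to the product ketone and ketene formation.

**Step 7**
Reactants: 14 methyl 2,4-bis(benzyloxy)-6-(2-oxononyl)benzoate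
Product: 15 methyl 2,4-dihydroxy-6-(2-oxononyl)benzoate
Conditions: H2 (1 atm), 10% Pd/C, EtOAc, rt
Reagents that add atoms: none
Why: Hydrogenolysis of the two benzyl aryl ethers; the ketone carbonyl is not benzylic and the ester is inert, so only the O–benzyl bonds should be cleaved.

**Step 8**
Reactants: 14 methyl 2,4-bis(benzyloxy)-6-(2-oxononyl)benzoate
Product: 16 methyl 2,4-bis(benzyloxy)-6-[(2-heptyl-1,3-dioxolan-2-yl)methyl]benzoate
Conditions: TMSOCH2CH2OTMS, TMSOTf (cat.), CH2Cl2, −78 → −20 °C; pyridine quench
Reagents that add atoms: 1,2-bis(trimethylsilyloxy)ethane, C[Si](C)(C)OCCO[Si](C)(C)C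
Why: Noyori ketalisation; it works at low temperature without a Brønsted acid, so the ketone is masked before it can enolise onto the neighbouring ester, and the dioxolane is needed to stop isocoumarin formation in steps 9 and 10.

**Step 9**
Reactants: 16 methyl 2,4-bis(benzyloxy)-6-[(2-heptyl-1,3-dioxolan-2-yl)methyl]benzoate
Product: 17 2,4-bis(benzyloxy)-6-[(2-heptyl-1,3-dioxolan-2-yl)methyl]benzoic acid
Conditions: KOH, DMSO/H2O, 90 °C; then cold 1 M HCl to pH 3, used at once
Reagents that add atoms: potassium hydroxide, [K+].[OH-]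
Why: Forcing saponification of a di-ortho-substituted benzoate by poorly solvated hydroxide in aqueous DMSO; benzyl ethers and the dioxolane are stable to base, and the ketal protects the enolisable ketone.

**Step 10**
Reactants: 17 2,4-bis(benzyloxy)-6-[(2-heptyl-1,3-dioxolan-2-yl)methyl]benzoic acid; 15 methyl 2,4-dihydroxy-6-(2-oxononyl)benzoate
Product: 18 methyl 4-({2,4-bis(benzyloxy)-6-[(2-heptyl-1,3-dioxolan-2-yl)methyl]benzoyl}oxy)-2-hydroxy-6-(2-oxononyl)benzoate
Conditions: DCC, DMAP (cat.), CH2Cl2, 0 °C → rt
Reagents that add atoms: none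
Why: Steglich esterification; the 2-OH of 15 is held in a hydrogen bond to the ester carbonyl and is crowded, so the free and more acidic 4-OH should be acylated, and the masked ketone of 17 cannot close onto the activated carboxyl.

**Step 11**
Reactants: 18 the protected depside from step 10
Product: 19 methyl 4-{[2,4-bis(benzyloxy)-6-(2-oxononyl)benzoyl]oxy}-2-hydroxy-6-(2-oxononyl)benzoate
Conditions: 1 M aq. HCl, THF, rt
Reagents that add atoms: water, O
Why: Acid-catalysed hydrolysis of a dialkyl-type dioxolane; it proceeds under mild aqueous acid at room temperature, where aryl ester, methyl ester and benzyl ethers should be stable.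

**Step 12**
Reactants: 19 methyl 4-{[2,4-bis(benzyloxy)-6-(2-oxononyl)benzoyl]oxy}-2-hydroxy-6-(2-oxononyl)benzoate
Product: 20 methyl 4-{[2,4-dihydroxy-6-(2-oxononyl)benzoyl]oxy}-2-hydroxy-6-(2-oxononyl)benzoate (CNP0110390.0)
Conditions: H2 (1 atm), 10% Pd/C, EtOAc, rt
Reagents that add atoms: none
Why: Neutral hydrogenolysis of the two benzyl ethers as the last step; the depside ester, the methyl ester and both non-benzylic ketones should be untouched.

**Compound list**
1 | 3,5-bis(benzyloxy)phenol | Oc1cc(OCc2ccccc2)cc(OCc2ccccc2)c1 | starting material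
2 | 3,5-bis(benzyloxy)-2-bromophenol | Oc1cc(OCc2ccccc2)cc(OCc2ccccc2)c1Br | intermediate
3 | [3,5-bis(benzyloxy)-2-bromophenoxy]trimethylsilane | C[Si](C)(C)Oc1cc(OCc2ccccc2)cc(OCc2ccccc2)c1Br | intermediate
4 | {2,4-bis(benzyloxy)-6-[(trimethylsilyl)oxy]phenyl}lithium (not isolated) | C[Si](C)(C)Oc1cc(OCc2ccccc2)cc(OCc2ccccc2)c1[Li] | intermediate
5 | lithium 3,5-bis(benzyloxy)-2-(trimethylsilyl)phenoxide (not isolated) | [Li+].[O-]c1cc(OCc2ccccc2)cc(OCc2ccccc2)c1[Si](C)(C)C | intermediate
6 | 3,5-bis(benzyloxy)-2-(trimethylsilyl)phenyl trifluoromethanesulfonate | C[Si](C)(C)c1c(OCc2ccccc2)cc(OCc2ccccc2)cc1OS(=O)(=O)C(F)(F)F | intermediate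
7 | dimethyl malonate | COC(=O)CC(=O)OC | starting material
8 | 3,5-bis(benzyloxy)benzyne (not isolated) | C1#CC(OCc2ccccc2)=CC(OCc2ccccc2)=C1 | intermediate
9 | cesium 3,5-bis(benzyloxy)-7-methoxy-8-(methoxycarbonyl)bicyclo[4.2.0]octa-1,3,5-trien-7-olate (not isolated) | COC(=O)C1c2cc(OCc3ccccc3)cc(OCc3ccccc3)c2C1([O-])OC.[Cs+] | intermediate
10 | dimethyl 3,5-bis(benzyloxy)homophthalate (methyl 2,4-bis(benzyloxy)-6-(2-methoxy-2-oxoethyl)benzoate) | COC(=O)Cc1cc(OCc2ccccc2)cc(OCc2ccccc2)c1C(=O)OC | intermediate
11 | 2-[3,5-bis(benzyloxy)-2-(methoxycarbonyl)phenyl]acetic acid | OC(=O)Cc1cc(OCc2ccccc2)cc(OCc2ccccc2)c1C(=O)OC | intermediate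
12 | heptylmagnesium bromide | CCCCCCC[Mg]Br | starting material
13 | methyl 2,4-bis(benzyloxy)-6-(2-chloro-2-oxoethyl)benzoate (not isolated) | ClC(=O)Cc1cc(OCc2ccccc2)cc(OCc2ccccc2)c1C(=O)OC | intermediate
14 | methyl 2,4-bis(benzyloxy)-6-(2-oxononyl)benzoate | CCCCCCCC(=O)Cc1cc(OCc2ccccc2)cc(OCc2ccccc2)c1C(=O)OC | intermediate
15 | methyl 2,4-dihydroxy-6-(2-oxononyl)benzoate | CCCCCCCC(=O)Cc1cc(O)cc(O)c1C(=O)OC | intermediate
16 | methyl 2,4-bis(benzyloxy)-6-[(2-heptyl-1,3-dioxolan-2-yl)methyl]benzoate | CCCCCCCC1(Cc2cc(OCc3ccccc3)cc(OCc3ccccc3)c2C(=O)OC)OCCO1 | intermediate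
17 | 2,4-bis(benzyloxy)-6-[(2-heptyl-1,3-dioxolan-2-yl)methyl]benzoic acid | CCCCCCCC1(Cc2cc(OCc3ccccc3)cc(OCc3ccccc3)c2C(=O)O)OCCO1 | intermediate
18 | methyl 4-({2,4-bis(benzyloxy)-6-[(2-heptyl-1,3-dioxolan-2-yl)methyl]benzoyl}oxy)-2-hydroxy-6-(2-oxononyl)benzoate | CCCCCCCC(=O)Cc1cc(OC(=O)c2c(OCc3ccccc3)cc(OCc3ccccc3)cc2CC2(CCCCCCC)OCCO2)cc(O)c1C(=O)OC | intermediate
19 | methyl 4-{[2,4-bis(benzyloxy)-6-(2-oxononyl)benzoyl]oxy}-2-hydroxy-6-(2-oxononyl)benzoate | CCCCCCCC(=O)Cc1cc(OC(=O)c2c(OCc3ccccc3)cc(OCc3ccccc3)cc2CC(=O)CCCCCCC)cc(O)c1C(=O)OC | intermediate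
20 | methyl 4-{[2,4-dihydroxy-6-(2-oxononyl)benzoyl]oxy}-2-hydroxy-6-(2-oxononyl)benzoate (CNP0110390.0) | CCCCCCCC(=O)Cc1cc(OC(=O)c2c(O)cc(O)cc2CC(=O)CCCCCCC)cc(O)c1C(=O)OC | target

**Step count**
Total: 12 steps. Longest linear sequence: 11 steps (steps 1–6 and 8–12; step 7 is the side branch to ring B).

**Steps most likely to fail, each with a fallback**

1. Step 4 (aryne insertion). The aryl anion may be protonated before it closes onto the ester, which would stop at simple C-arylation of the malonate; the nucleophile may add to the wrong aryne carbon; or the acidic product may be arylated again. The fallback builds the homophthalate by lateral metalation. It replaces compounds 1 to 9, so it sets out not from a numbered compound but from purchasable methyl orsellinate F1, and it comes back to the route at 10. Methyl orsellinate F1 would be benzylated on both phenols (BnBr, K2CO3, DMF, 60 °C) to methyl 2,4-bis(benzyloxy)-6-methylbenzoate F2. LDA (2 equiv, THF, −78 °C) would then deprotonate the C6 methyl group ortho to the ester, and trapping of the benzylic anion with dimethyl carbonate should give 10.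

2. Step 1 (bromination). Positional control may be lost through attack at C4 between the two benzyloxy groups, and the very electron-rich ring may be brominated twice. The fallback places the silyl group by directed ortho-metalation instead of by halogenation; it sets out from 1 and comes back at 6.
   - 1 would be carbamoylated with isopropyl isocyanate (cat. Et3N, CH2Cl2) to 3,5-bis(benzyloxy)phenyl N-isopropylcarbamate F3.
   - In one flask F3 would be N-silylated (TBSOTf, TMEDA, Et2O) to the N-(tert-butyldimethylsilyl) carbamate F4.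
   - F4 would be lithiated (n-BuLi, TMEDA, −78 °C) at the position between the carbamate and a benzyloxy group and quenched with TMSCl, giving the N-silyl 2-(trimethylsilyl) carbamate F5.
   - Work-up with aqueous NaHSO4 would remove the N-silyl group and leave 3,5-bis(benzyloxy)-2-(trimethylsilyl)phenyl N-isopropylcarbamate F6.
   - Et2NH and DBU in MeCN at 40 °C would cleave the carbamate to 3,5-bis(benzyloxy)-2-(trimethylsilyl)phenol F7, which PhNTf2 in the same flask should convert to 6.

3. Step 11 (ketal hydrolysis). Under acid the unveiled ring A ketone may enolise and its enol oxygen may attack the neighbouring depside carbonyl, expelling the ring B phenol and closing an isocoumarin; the ketal cleavage may also stall. The fallback masks the ketone as a dithioketal that is removed by a thiophilic metal salt at neutral pH; it sets out from 14 and comes back at 19.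
   - 14 would be treated with ethane-1,2-dithiol and catalytic I2 in CH2Cl2 to give methyl 2,4-bis(benzyloxy)-6-[(2-heptyl-1,3-dithiolan-2-yl)methyl]benzoate F8.
   - KOH in DMSO/H2O at 90 °C would hydrolyse the ester to 2,4-bis(benzyloxy)-6-[(2-heptyl-1,3-dithiolan-2-yl)methyl]benzoic acid F9.
   - DCC/DMAP coupling of F9 with 15 would give the dithiolane depside methyl 4-({2,4-bis(benzyloxy)-6-[(2-heptyl-1,3-dithiolan-2-yl)methyl]benzoyl}oxy)-2-hydroxy-6-(2-oxononyl)benzoate F10.
   - HgCl2 and CaCO3 in MeCN/H2O at rt should release the ketone and give 19, which would be freed of sulfur and mercury residues before the hydrogenolysis of step 12.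

**Further compounds**
F1 | step 4 | methyl orsellinate (methyl 2,4-dihydroxy-6-methylbenzoate) | COC(=O)c1c(C)cc(O)cc1O
F2 | step 4 | methyl 2,4-bis(benzyloxy)-6-methylbenzoate | COC(=O)c1c(C)cc(OCc2ccccc2)cc1OCc1ccccc1
F3 | step 1 | 3,5-bis(benzyloxy)phenyl N-isopropylcarbamate | CC(C)NC(=O)Oc1cc(OCc2ccccc2)cc(OCc2ccccc2)c1
F4 | step 1 | 3,5-bis(benzyloxy)phenyl N-(tert-butyldimethylsilyl)-N-isopropylcarbamate | CC(C)N([Si](C)(C)C(C)(C)C)C(=O)Oc1cc(OCc2ccccc2)cc(OCc2ccccc2)c1
F5 | step 1 | 3,5-bis(benzyloxy)-2-(trimethylsilyl)phenyl N-(tert-butyldimethylsilyl)-N-isopropylcarbamate | CC(C)N([Si](C)(C)C(C)(C)C)C(=O)Oc1cc(OCc2ccccc2)cc(OCc2ccccc2)c1[Si](C)(C)C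
F6 | step 1 | 3,5-bis(benzyloxy)-2-(trimethylsilyl)phenyl N-isopropylcarbamate | CC(C)NC(=O)Oc1cc(OCc2ccccc2)cc(OCc2ccccc2)c1[Si](C)(C)C
F7 | step 1 | 3,5-bis(benzyloxy)-2-(trimethylsilyl)phenol | Oc1cc(OCc2ccccc2)cc(OCc2ccccc2)c1[Si](C)(C)C
F8 | step 11 | methyl 2,4-bis(benzyloxy)-6-[(2-heptyl-1,3-dithiolan-2-yl)methyl]benzoate | CCCCCCCC1(Cc2cc(OCc3ccccc3)cc(OCc3ccccc3)c2C(=O)OC)SCCS1
F9 | step 11 | 2,4-bis(benzyloxy)-6-[(2-heptyl-1,3-dithiolan-2-yl)methyl]benzoic acid | CCCCCCCC1(Cc2cc(OCc3ccccc3)cc(OCc3ccccc3)c2C(=O)O)SCCS1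
F10 | step 11 | methyl 4-({2,4-bis(benzyloxy)-6-[(2-heptyl-1,3-dithiolan-2-yl)methyl]benzoyl}oxy)-2-hydroxy-6-(2-oxononyl)benzoate | CCCCCCCC(=O)Cc1cc(OC(=O)c2c(OCc3ccccc3)cc(OCc3ccccc3)cc2CC2(CCCCCCC)SCCS2)cc(O)c1C(=O)OC
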